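**Assumption:** the target has no stereocentre, so the SMILES defines one achiral compound and no stereocontrol is needed; the catalyst (2-hydroxybenzyl)diphenylphosphine oxide, O=P(Cc1ccccc1O)(c1ccccc1)c1ccccc1, is taken as purchasable, and step 1 releases only water.

**Retrosynthetic overview**
1. The target is the docosyl ester of an intact catechol acid; the benzene ring is bought, so no ring is formed.
2. The only disconnection is the ester alkyl C–O bond (carboxylate O to CH2), giving 2,3-dihydroxybenzoic acid 1 as the O-nucleophile and 1-docosanol 2 as the electrophile after catalytic activation.
3. No protecting groups: the carboxylate is the only anion present, so the two phenols are left untouched.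

**Step 1**
Reactants: 1 2,3-dihydroxybenzoic acid (1.1 equiv); 2 1-docosanol (1.0 equiv)
Product: 3 docosyl 2,3-dihydroxybenzoate (gentiside J)
Conditions: (2-hydroxybenzyl)diphenylphosphine oxide (10 mol%), xylenes (0.3 M), reflux (ca. 140 °C), Dean–Stark, N2, 36 h; aqueous wash, then recrystallisation from hexane/EtOH
Reagents that add atoms: none
Why: Proposed new method: a phosphine-oxide-catalysed, redox-neutral Mitsunobu-type dehydrative O-alkylation, here extended to an unprotected catechol/salicylic acid — acid 1 (pKa about 2.9, carboxylate stabilised by the 2-OH hydrogen bond) protonates the P=O of the catalyst, the catalyst's phenol arm closes onto phosphorus with loss of water (removed azeotropically) to give a cyclic aryloxyphosphonium 2,3-dihydroxybenzoate, alcohol 2 opens this ring to a docosyloxyphosphonium carboxylate ion pair, and the carboxylate, the only anion present (the phenols, pKa above 9, stay neutral), displaces the phosphine oxide by SN2 at the unhindered primary carbon to form the ester C–O bond and return the catalyst, while any leakage through an acyloxyphosphonium or through acid-catalysed acyl substitution gives the same achiral ester; the closest known reaction type is the catalytic Mitsunobu esterification of nitrobenzoic acids with this phosphine oxide, which to my knowledge has not been shown with free phenolic or catechol acids; no stereocentre is formed.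

**Compound list**
1 | 2,3-dihydroxybenzoic acid | O=C(O)c1cccc(O)c1O | starting material
2 | 1-docosanol (behenyl alcohol, unbranched C22 primary alcohol) | CCCCCCCCCCCCCCCCCCCCCCO | starting material
3 | docosyl 2,3-dihydroxybenzoate (gentiside J, achiral) | CCCCCCCCCCCCCCCCCCCCCCOC(=O)c1cccc(O)c1O | target

**Total step count:** 1
**Longest linear sequence:** 1

**Steps most likely to fail** (the route has one step, so there is one entry)

Step 1, the proposed new step. The risks are:
- acid 1 may be too weak an acid to drive the cyclodehydration of the catalyst at a useful rate;
- the free phenols of 1 or 3 may reversibly trap the cyclic phosphonium as aryloxyphosphonium species and slow turnover;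
- 1 may partly self-condense or decarboxylate at 140 °C.

Fallback, known chemistry with a different approach: the alcohol is turned into a separate alkyl electrophile and the carboxylate is alkylated under weak base. It sets out from 2, which is converted by an Appel bromination (CBr4, PPh3, CH2Cl2, 0 °C to rt) into 1-bromodocosane F1. Acid 1 is then stirred with KHCO3 (1.2 equiv) in DMF at 60 °C under N2 and alkylated with F1 in an SN2 reaction. Bicarbonate deprotonates only the carboxylic acid, so the phenols are not alkylated. The fallback comes back to the route at 3.

**Further compounds**
F1 | step 1 | 1-bromodocosane | CCCCCCCCCCCCCCCCCCCCCCBr
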